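**Retrosynthetic overview**
- Allylic alcohol terminus ⇐ terminal alkyne (Zr-catalysed methylalumination, then formaldehyde); alkyne ⇐ primary chloride + acetylide.
- The two inner E-trisubstituted alkenes ⇐ two sp3–sp2 cross-couplings (B-alkyl Suzuki, then Negishi) with one C5 unit, (E)-5-chloro-2-iodopent-2-ene, made from pent-3-yn-1-ol.
- Tertiary carbinol ⇐ spiro-epoxide ⇐ exocyclic methylene ⇐ (S)-2-ethenyl-3,3-dimethylcyclohexanone.
- Key disconnection: that cyclohexanone ⇐ spiro vinyl epoxide on a cyclopentane, by a Pd-catalysed asymmetric semipinacol ring expansion (1,2-shift of the CMe2 ring carbon) that sets the ring CH stereocentre.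
- Ring order: the carbocycle is bought as 2,2-dimethylcyclopentanone and enlarged once to the only ring of the target; the vinyl epoxide comes from the ketone and allyl bromide through a sulfonium ylide.

Assumption: the SMILES is read as (2E,6E,10E)-13-[(1S,2S)-2-hydroxy-2,6,6-trimethylcyclohexyl]-3,7,11-trimethyltrideca-2,6,10-trien-1-ol (OH trans to the side chain); in SMILES of metallocenes the cyclopentadienyl rings are drawn as σ-bonded C5H5 groups.

**Route**

Step 1
Reactants: 1 2,2-dimethylcyclopentan-1-one; 2 allyl bromide (3-bromoprop-1-ene)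
Product: 5 2-ethenyl-4,4-dimethyl-1-oxaspiro[2.4]heptane (racemic diastereomer mixture), via sulfonium salt 3 (not isolated), via sulfonium ylide 4 (not isolated)
Conditions: tetrahydrothiophene, THF, 23 °C, 16 h; KOt-Bu, −78 °C; then 1, −78 → 0 °C
Reagents that add atoms: none
Why: Corey–Chaykovsky-type epoxidation with a semi-stabilised allyl sulfonium ylide gives the vinyl oxirane, and its stereocentres do not matter because the spiro carbon becomes the carbonyl carbon and the allylic centre is equilibrated in step 2.

Step 2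
Reactants: 5 2-ethenyl-4,4-dimethyl-1-oxaspiro[2.4]heptane
Product: 6 (2S)-2-ethenyl-3,3-dimethylcyclohexan-1-one
Conditions: Pd2(dba)3·CHCl3 (2.5 mol%), DACH-phenyl Trost ligand (7.5 mol%, enantiomer giving the 2S ketone), Bu4NCl (10 mol%), CH2Cl2, 23 °C
Reagents that add atoms: none
Why: Proposed new method: a palladium-catalysed dynamic kinetic asymmetric semipinacol ring expansion in which zerovalent palladium ionises the allylic C–O bond of every stereoisomer of 5 to a zwitterionic π-allylpalladium tertiary alkoxide that has no carbinol hydrogen for the usual hydride shift, so the alkoxide pushes the more electron-rich quaternary ring carbon (CMe2) in a 1,2-shift onto the adjacent allyl terminus anti to palladium, enlarging the cyclopentane to the cyclohexanone and releasing the catalyst, while chloride-accelerated π–σ–π interconversion through the unsubstituted CH2 terminus equilibrates the allyl faces faster than migration so that the chiral ligand pocket selects the face that gives (2S)-6; the closest known reaction types are the palladium-catalysed asymmetric Wagner–Meerwein shift of allenylcyclobutanols (same π-allyl/alkyl-shift event, but strain-driven and giving quaternary centres) and the palladium-catalysed dynamic kinetic asymmetric substitution of vinyl epoxides, neither shown for an unstrained spiro vinyl epoxide or a tertiary α-vinyl stereocentre.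

Step 3
Reactants: 6 (2S)-2-ethenyl-3,3-dimethylcyclohexan-1-one
Product: 7 (2S)-2-ethenyl-1,1-dimethyl-3-methylidenecyclohexane
Conditions: Cp2TiMe2 (2 equiv), toluene, 65 °C, dark
Reagents that add atoms: dimethyltitanocene Cp2TiMe2, C[Ti](C)(C1C=CC=C1)C1C=CC=C1
Why: Petasis methylenation through a non-basic titanium carbene converts the hindered, epimerisable β,γ-unsaturated ketone into the exocyclic alkene without touching the C2 stereocentre or conjugating the vinyl group.

Step 4
Reactants: 7 (2S)-2-ethenyl-1,1-dimethyl-3-methylidenecyclohexane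
Product: 8 (3S,4S)-4-ethenyl-5,5-dimethyl-1-oxaspiro[2.5]octane
Conditions: mCPBA (1.05 equiv), NaHCO3, CH2Cl2, −20 → 0 °C
Reagents that add atoms: 3-chloroperoxybenzoic acid (mCPBA), OOC(=O)c1cccc(Cl)c1
Why: Prilezhaev epoxidation picks the 1,1-disubstituted alkene (about twentyfold more reactive than the vinyl group) and attacks the face anti to the syn-axial methyl of the gem-dimethyl group in the vinyl-equatorial conformer, so oxygen ends equatorial and trans to the vinyl group (3S), with the minor epimer removed by chromatography.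

Step 5
Reactants: 8 (3S,4S)-4-ethenyl-5,5-dimethyl-1-oxaspiro[2.5]octane
Product: 9 (1S,2S)-2-ethenyl-1,3,3-trimethylcyclohexan-1-ol
Conditions: LiAlH4, Et2O, 0 → 23 °C; NaOH/H2O work-up
Reagents that add atoms: none
Why: Hydride opening of the epoxide by SN2 attack at the unhindered CH2 turns it into the methyl group and leaves the tertiary C–O stereocentre untouched, giving the alcohol with OH trans to the vinyl group.

Step 6
Reactants: 10 pent-3-yn-1-ol
Product: 11 5-chloropent-2-yne
Conditions: SOCl2, pyridine, CHCl3, 0 → 60 °C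
Reagents that add atoms: thionyl chloride, O=S(Cl)Cl
Why: Chlorodehydroxylation of the primary alcohol (SN2 on the chlorosulfite) removes the hydroxyl that would direct zirconium to the wrong alkyne carbon in step 7 and installs the later organometallic handle.

Step 7
Reactants: 11 5-chloropent-2-yne
Product: 13 (2E)-5-chloro-2-iodopent-2-ene, via alkenyl-ZrCp2Cl 12 (not isolated)
Conditions: Cp2Zr(H)Cl (2 equiv), THF, 50 °C; then I2, 0 °C
Reagents that add atoms: iodine, II
Why: Hydrozirconation–iodination adds Zr–H syn, excess reagent equilibrates zirconium onto the less hindered methyl-bearing carbon (about 9:1 or better, minor isomer removed), and iodinolysis with retention gives the (E)-2-iodoalkene while the alkyl chloride stays inert.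

Step 8
Reactants: 9 (1S,2S)-2-ethenyl-1,3,3-trimethylcyclohexan-1-ol; 13 (2E)-5-chloro-2-iodopent-2-ene
Product: 15 (1S,2S)-2-[(3E)-6-chloro-3-methylhex-3-en-1-yl]-1,3,3-trimethylcyclohexan-1-ol, via alkylborane 14 (not isolated)
Conditions: 9-BBN (1.3 equiv), THF, 0 → 23 °C; then 13, Pd(dppf)Cl2 (5 mol%), 3 M aq NaOH, THF, 40 °C
Reagents that add atoms: none
Why: Anti-Markovnikov hydroboration of the vinyl group followed by B-alkyl Suzuki–Miyaura coupling with retention of the vinyl iodide geometry builds the first E-trisubstituted alkene, with the tertiary alcohol and the primary chloride as spectators.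

Step 9
Reactants: 15 (1S,2S)-2-[(3E)-6-chloro-3-methylhex-3-en-1-yl]-1,3,3-trimethylcyclohexan-1-ol; 13 (2E)-5-chloro-2-iodopent-2-ene
Product: 18 (1S,2S)-2-[(3E,7E)-10-chloro-3,7-dimethyldeca-3,7-dien-1-yl]-1,3,3-trimethylcyclohexan-1-ol, via alkylmagnesium chloride 16 (not isolated), via alkylzinc chloride 17 (not isolated)
Conditions: i-PrMgCl (1.0 equiv), THF, 0 °C; Mg, THF, 60 °C; ZnCl2, 0 °C; then 13, Pd(dppf)Cl2 (3 mol%), THF, 45 °C
Reagents that add atoms: none
Why: After O–H deprotonation, magnesium insertion into the primary chloride, transmetalation to zinc and Negishi coupling with a second portion of 13 install the second E-trisubstituted alkene with retention, the vinyl iodide reacting far faster than any alkyl chloride.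

Step 10
Reactants: 18 (1S,2S)-2-[(3E,7E)-10-chloro-3,7-dimethyldeca-3,7-dien-1-yl]-1,3,3-trimethylcyclohexan-1-ol
Product: 19 (1S,2S)-2-[(3E,7E)-3,7-dimethyldodeca-3,7-dien-11-yn-1-yl]-1,3,3-trimethylcyclohexan-1-ol
Conditions: LiC≡CH·H2NCH2CH2NH2 (3 equiv), NaI (10 mol%), DMSO, 23 → 40 °C
Reagents that add atoms: lithium acetylide ethylenediamine complex LiC≡CH·H2NCH2CH2NH2, [Li]C#C.NCCN
Why: SN2 alkynylation of the primary chloride (iodide-catalysed Finkelstein activation) by lithium acetylide in DMSO gives the terminal alkyne needed for the final methylmetalation.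

Step 11
Reactants: 19 (1S,2S)-2-[(3E,7E)-3,7-dimethyldodeca-3,7-dien-11-yn-1-yl]-1,3,3-trimethylcyclohexan-1-ol
Product: 22 preluffariellolide A, (2E,6E,10E)-13-[(1S,2S)-2-hydroxy-2,6,6-trimethylcyclohexyl]-3,7,11-trimethyltrideca-2,6,10-trien-1-ol, via alkenyl-AlMe2 20 (not isolated), via Li[alkenyl-AlMe2Bu] 21 (not isolated)
Conditions: AlMe3 (4 equiv), Cp2ZrCl2 (25 mol%), CH2Cl2, 0 → 23 °C; volatiles removed; n-BuLi, THF, −78 °C; (CH2O)n, −78 → 23 °C; aq. work-up
Reagents that add atoms: trimethylaluminium AlMe3, C[Al](C)C; paraformaldehyde (formaldehyde unit), C=O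
Why: Negishi zirconium-catalysed carboalumination adds methyl and aluminium syn with aluminium on the terminal carbon, and hydroxymethylation of the derived alanate with formaldehyde proceeds with retention to give the (2E)-allylic alcohol directly, the tertiary alcohol being carried as its aluminium alkoxide and the trisubstituted alkenes being inert.

**Compound list**
1 | 2,2-dimethylcyclopentan-1-one | CC1(C)CCCC1=O | starting material
2 | allyl bromide (3-bromoprop-1-ene) | C=CCBr | starting material
3 | 1-(prop-2-en-1-yl)thiolan-1-ium bromide | C=CC[S+]1CCCC1.[Br-] | intermediate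
4 | allyl ylide of the 1-(prop-2-en-1-yl)thiolan-1-ium ion | C=C[CH-][S+]1CCCC1 | intermediate
5 | 2-ethenyl-4,4-dimethyl-1-oxaspiro[2.4]heptane (racemic diastereomer mixture) | C=CC1OC12CCCC2(C)C | intermediate
6 | (2S)-2-ethenyl-3,3-dimethylcyclohexan-1-one | C=C[C@H]1C(C)(C)CCCC1=O | intermediate
7 | (2S)-2-ethenyl-1,1-dimethyl-3-methylidenecyclohexane | C=C[C@H]1C(C)(C)CCCC1=C | intermediate
8 | (3S,4S)-4-ethenyl-5,5-dimethyl-1-oxaspiro[2.5]octane | C=C[C@H]1C(C)(C)CCC[C@]12OC2 | intermediate
9 | (1S,2S)-2-ethenyl-1,3,3-trimethylcyclohexan-1-ol | C=C[C@H]1C(C)(C)CCC[C@]1(C)O | intermediate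
10 | pent-3-yn-1-ol | CC#CCCO | starting material
11 | 5-chloropent-2-yne | CC#CCCCl | intermediate
12 | chlorido[(2E)-5-chloropent-2-en-2-yl]bis(cyclopentadienyl)zirconium, Cp2Zr(Cl)R | C/C(=C\CCCl)[Zr](Cl)(C1C=CC=C1)C1C=CC=C1 | intermediate
13 | (2E)-5-chloro-2-iodopent-2-ene | C/C(I)=C\CCCl | intermediate
14 | 9-{2-[(1S,2S)-2-hydroxy-2,6,6-trimethylcyclohexyl]ethyl}-9-borabicyclo[3.3.1]nonane | B1(CC[C@H]3C(C)(C)CCC[C@]3(C)O)C2CCCC1CCC2 | intermediate
15 | (1S,2S)-2-[(3E)-6-chloro-3-methylhex-3-en-1-yl]-1,3,3-trimethylcyclohexan-1-ol | ClCC/C=C(\C)CC[C@H]1C(C)(C)CCC[C@]1(C)O | intermediate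
16 | bis(chloromagnesium) derivative of 15 (C–MgCl in place of C–Cl, O–MgCl in place of O–H) | Cl[Mg]CC/C=C(\C)CC[C@H]1C(C)(C)CCC[C@]1(C)O[Mg]Cl | intermediate
17 | alkylzinc chloride from 16 (C–ZnCl, O–MgCl) | Cl[Zn]CC/C=C(\C)CC[C@H]1C(C)(C)CCC[C@]1(C)O[Mg]Cl | intermediate
18 | (1S,2S)-2-[(3E,7E)-10-chloro-3,7-dimethyldeca-3,7-dien-1-yl]-1,3,3-trimethylcyclohexan-1-ol | ClCC/C=C(\C)CC/C=C(\C)CC[C@H]1C(C)(C)CCC[C@]1(C)O | intermediate
19 | (1S,2S)-2-[(3E,7E)-3,7-dimethyldodeca-3,7-dien-11-yn-1-yl]-1,3,3-trimethylcyclohexan-1-ol | C#CCC/C=C(\C)CC/C=C(\C)CC[C@H]1C(C)(C)CCC[C@]1(C)O | intermediate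
20 | (E)-alkenyl(dimethyl)alane from 19 (terminal C–AlMe2, tertiary O–AlMe2) | C[Al](C)/C=C(\C)CC/C=C(\C)CC/C=C(\C)CC[C@H]1C(C)(C)CCC[C@]1(C)O[Al](C)C | intermediate
21 | lithium butyl(dimethyl)alkenylalanate from 20 | [Li+].CCCC[Al-](C)(C)/C=C(\C)CC/C=C(\C)CC/C=C(\C)CC[C@H]1C(C)(C)CCC[C@]1(C)O[Al](C)C | intermediate
22 | preluffariellolide A, (2E,6E,10E)-13-[(1S,2S)-2-hydroxy-2,6,6-trimethylcyclohexyl]-3,7,11-trimethyltrideca-2,6,10-trien-1-ol | C/C(=C\CO)CC/C=C(\C)CC/C=C(\C)CC[C@H]1C(C)(C)CCC[C@]1(C)O | target

**Step count and risks**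
Total: 11 steps. Longest linear sequence: 9 steps (steps 1–5 and 8–11, from 1); fragment 13 takes steps 6–7.

Steps most likely to fail:

Step 2 (the proposed new ring expansion). The shift may outrun π–σ–π equilibration and give low ee, the ring CH2 may migrate instead of the quaternary carbon, or the alkoxide may close on the far allyl terminus to a 2,5-dihydrofuran. The sense of induction has to be found by experiment. The fallback uses known chemistry only, sets out from 1 and comes back at 6. Wittig olefination of 1 with allylidenetriphenylphosphorane gives (E)-2,2-dimethyl-1-(prop-2-en-1-ylidene)cyclopentane F1. Shi asymmetric epoxidation of its trisubstituted alkene (fructose-derived ketone, KHSO5; catalyst enantiomer chosen for the 2S epoxide) gives (2S)-2-ethenyl-4,4-dimethyl-1-oxaspiro[2.4]heptane F2. The bulky Lewis acid MeAl(OAr)2 (Ar = 4-bromo-2,6-di-tert-butylphenyl) then induces the stereospecific semipinacol ring expansion of F2, with the CMe2 carbon entering anti to the breaking allylic C–O bond (inversion), which delivers 6.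

Step 4 (face selectivity of the epoxidation). The ring is flexible, and reaction through the vinyl-axial conformer would give the cis epimer. The fallback sets out from 7 and comes back at 9, bypassing 8, and replaces electrophilic oxygen transfer by nucleophilic capture. Oxymercuration of 7 with Hg(OAc)2 in THF/H2O gives acetoxy{[(1S,2S)-2-ethenyl-1-hydroxy-3,3-dimethylcyclohexyl]methyl}mercury F3, water entering the tertiary carbon from the unhindered equatorial side. NaBH4/NaOH demercuration of F3 then gives 9.

Step 1 (semi-stabilised ylide against a hindered, enolisable ketone). Conversion may be low. The fallback sets out from 1 and comes back at 5. Addition of 1-chloroallyllithium (allyl chloride, LiN(i-Pr)2, THF, −78 °C) to 1 gives the chlorohydrin 1-(1-chloroprop-2-en-1-yl)-2,2-dimethylcyclopentan-1-ol F4, which KOt-Bu closes to 5.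

Further compounds
F1 | step 2 | (E)-2,2-dimethyl-1-(prop-2-en-1-ylidene)cyclopentane | C=C/C=C1\CCCC1(C)C
F2 | step 2 | (2S)-2-ethenyl-4,4-dimethyl-1-oxaspiro[2.4]heptane | C=C[C@@H]1OC12CCCC2(C)C
F3 | step 4 | acetoxy{[(1S,2S)-2-ethenyl-1-hydroxy-3,3-dimethylcyclohexyl]methyl}mercury | C=C[C@H]1C(C)(C)CCC[C@]1(C[Hg]OC(C)=O)O
F4 | step 1 | 1-(1-chloroprop-2-en-1-yl)-2,2-dimethylcyclopentan-1-ol | C=CC(Cl)C1(O)CCCC1(C)C
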